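(The earlier runs and the new flask stem from a simulated flask with constants of no real substance.)

The ratio [isomer of the product]/[target], two peaks summed over a run, carries the question: the asked share of target (the selectivity) equals one over one plus this ratio.

| flask | starting material | catalyst | temperature | remark | time |
|---|---|---|---|---|---|
| spring | 0.43 M (fed, over 8.0 min) | 0.087 mol% | 45 °C | run made earlier |  |
| winter | 0.43 M (fed, over 8.0 min) | 0.2 mol% | 65 °C | run made earlier |  |
| dawn | 0.86 M (fed, over 8.0 min) | 0.13 mol% | 45 °C | run made earlier |  |
| south-west | 0.43 M | 0.13 mol% | 50 °C | everything together at the start | 8.0 min |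
| west | 0.43 M (fed, over 8.0 min) | 0.13 mol% | 80 °C |  | 8.0 min |

| run | time / min | target / % | isomer of the product / % | starting material / % |
|---|---|---|---|---|
| spring | 2.50 | 0.1 | 0 | 29.7 |
| spring | 4.00 | 0.7 | 0 | 48.5 |
| spring | 8.00 | 1.7 | 0.7 | 92.2 |
| spring | 15.0 | 5.6 | 0.8 | 76.3 |
| spring | 30.0 | 10.9 | 0 | 53.7 |
| winter | 0.833 | 0.4 | 0.5 | 10.0 |
| winter | 3.00 | 2.9 | 0 | 33.2 |
| winter | 4.00 | 3.8 | 0 | 42.3 |
| winter | 6.00 | 8.5 | 0.5 | 56.1 |
| winter | 10.0 | 18.4 | 1.1 | 53.1 |
| dawn | 6.00 | 3.9 | 0 | 66.5 |
| dawn | 12.0 | 11.5 | 0.6 | 66.6 |
| dawn | 15.0 | 13.2 | 0.3 | 57.6 |
| dawn | 25.0 | 23.0 | 0 | 38.7 |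
| dawn | 30.0 | 25.8 | 0.3 | 31.2 |

(readings scatter by 0.5 percentage points)

- the earlier runs were read with a standard deviation of 0.5 percentage points
- in a conversion other conformer counts as not yet reacted
- percentages count the whole charge, also what has not yet gone in

* the winner by share of target in all that became target or isomer of the product; "neither" if no more than 2 percentage points parts them (south-west / west / neither)
* share of target in all that became target or isomer of the product, south-west
* share of target in all that became target or isomer of the product, west

I first set out the spring flask as a ladder of time scales. The lowest rung was the feed, over in 8.0 min. After it, from 15.0 min to 30.0 min, the starting material readings fell with a half-life of 29.6 min, a slower rung. Over the same minutes the target readings, set against the mean starting material, gave a half-life of 128 min for that path, slower again, so target took 23.1 % of the fall.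

The top rung was the isomer, whose single readings sit near the scatter of 0.5 percentage points, so I summed them. Spring and dawn together, at 45 °C, gave a ratio of 2.80 %, which put the isomer clock of the spring flask at 4571 min. Winter, at 65 °C, gave 6.18 %, so the ratio rose with temperature.

Carrying the same factor per degree onward, I reckoned the isomer ratio of west, at 80 °C, as 11.2 %, and that of south-west, at 50 °C, as 3.41 %. These gave shares of 89.9 % and 96.7 %. No earlier run told me what an all-at-once start does to the ratio.

The forecast named south-west, with 97 % for south-west and 91 % for west, slightly above my west share, holding that “isomer formation probably has the higher activation energy”.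

The flasks gave south-west as the winner, with 98.8 % for south-west and 90.9 % for west.

    starting material ⇌ other conformer (K = 0.450, k = 0.00100 /s, Ea = 94.0 kJ/mol, ΔH = 18.0 kJ/mol)
    starting material + catalyst → catalyst + target (k = 1.80 /M/s, Ea = 52.0 kJ/mol)
    catalyst + other conformer → catalyst + isomer of the product (k = 1.40 /M/s, Ea = 44.0 kJ/mol)
    2 starting material → homo dimer (k = 0.00540 /M/s, Ea = 66.0 kJ/mol)
    (constants at 80 °C)

The isomer ratio of west came to 10.01 % against my 11.2 %, while south-west came to 1.21 %, below my 3.41 %. Temperature was the largest single effect: south-west taken to the temperature of west fell from 98.8 % to 87.3 %. The same flask as west with 0.52 mol% of catalyst held 45.2 % of target at the end, and its isomer ratio stood at 8.23 %, below the 10.01 % of west, for a share of 92.4 %.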